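**Retrosynthetic overview**

1. The target is 1-(3,5-dihydroxyphenyl)henicosan-2-one. On its single benzene ring the carbon chain at C1' is meta to both hydroxyls (C3', C5'), so neither oxygen can direct a C–C bond to C1'. The ring is therefore built with the 1,3,5-pattern already in place.
2. Endgame, read backwards: cleavage of the two aryl ethyl ethers; C2 ketone by oxidation of a carbinol; desilylation; ethylation of the phenol freed in the annulation, so that the oxidation meets no free phenol and one reagent later frees both hydroxyls.
3. Key disconnection: the benzene ring comes from a 3-substituted cyclobutenone and ethoxyacetylene (vinylketene/ynol ether [2+2], 4π opening, 6π closure; two new C–C bonds).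
4. The cyclobutenone comes from a dichloroketene [2+2] on a terminal alkyne and dechlorination; the alkyne from icosanal and propargyl bromide; icosanal from 1-eicosanol.
5. Ring order: the four-membered ring first (step 4), then the benzene ring (step 6), the cyclobutenone being consumed in making it.

Key step: step 6

Remark: the target has no stereocentre, so the achiral ketone is the compound asked for. The carbinol carbon carried from step 2 to step 8 is racemic and is erased in step 9.

**Route**

Step 1
Reactants: 1 1-eicosanol
Product: 2 icosanal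
Conditions: TEMPO (10 mol%), PhI(OAc)2 (1.1 equiv), CH2Cl2, 30 °C
Reagents that add atoms: none
Why: TEMPO-catalysed oxoammonium oxidation with PhI(OAc)2 as terminal oxidant should stop at the aldehyde under anhydrous conditions and runs warm enough to keep the waxy C20 alcohol in solution.

Step 2
Reactants: 2 icosanal; 3 propargyl bromide
Product: 5 rac-tricos-1-yn-4-ol, via allenylzinc bromide 4 (not isolated)
Conditions: Zn dust (1.5 equiv, activated), THF, 0 °C to rt; then 1 M HCl
Reagents that add atoms: none
Why: In this Barbier propargylation zinc inserts into the bromide to give the allenylzinc species, which adds to the aldehyde through a cyclic SE2' transition state to give the homopropargylic alcohol; the new carbinol centre is left racemic because it becomes the C2 carbonyl.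

Step 3
Reactants: 5 rac-tricos-1-yn-4-ol
Product: 6 rac-triisopropyl(tricos-1-yn-4-yloxy)silane
Conditions: TIPSOTf (1.2 equiv), 2,6-lutidine (1.5 equiv), CH2Cl2, 0 °C to rt
Reagents that add atoms: triisopropylsilyl trifluoromethanesulfonate, CC(C)[Si](OS(=O)(=O)C(F)(F)F)(C(C)C)C(C)C
Why: Silylation with a silyl triflate and a hindered base should protect the hindered secondary alcohol as a TIPS ether, which tolerates zinc chloride, acetic acid, heat and carbonate and is too poor a leaving group to be eliminated from the later cyclobutenone.

Step 4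
Reactants: 6 rac-triisopropyl(tricos-1-yn-4-yloxy)silane; 7 trichloroacetyl chloride
Product: 9 rac-4,4-dichloro-3-{2-[(triisopropylsilyl)oxy]henicosyl}cyclobut-2-en-1-one, via dichloroketene 8 (not isolated)
Conditions: 7 (2 equiv, slow addition), Zn–Cu couple (3 equiv), Et2O/DME, rt
Reagents that add atoms: none
Why: Dichloroketene, formed by zinc dechlorination of the acid chloride, undergoes the known [2+2] cycloaddition with a terminal alkyne, the ketene carbonyl carbon bonding to the nucleophilic terminal CH so that the chain ends at C3; DME ties up the zinc chloride.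

Step 5
Reactants: 9 rac-4,4-dichloro-3-{2-[(triisopropylsilyl)oxy]henicosyl}cyclobut-2-en-1-one
Product: 10 rac-3-{2-[(triisopropylsilyl)oxy]henicosyl}cyclobut-2-en-1-one
Conditions: Zn dust (4 equiv), AcOH, TMEDA, EtOH, 0 °C to rt
Reagents that add atoms: none
Why: Zinc reductive dechlorination of the α,α-dichloroketone, buffered by TMEDA and acetic acid, should remove both chlorines without the acid-promoted shift to the 2,4-dichloro isomer.

Step 6
Reactants: 10 rac-3-{2-[(triisopropylsilyl)oxy]henicosyl}cyclobut-2-en-1-one; 11 ethoxyacetylene
Product: 16 rac-3-ethoxy-5-{2-[(triisopropylsilyl)oxy]henicosyl}phenol, via vinylketene 12 (not isolated), via 4-vinylcyclobutenone 13 (not isolated), via dienylketene 14 (not isolated), via cyclohexa-2,4-dienone 15 (not isolated)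
Conditions: 11 (3 equiv), PhMe, 80 °C, sealed tube, Ar
Reagents that add atoms: none
Why: Heat opens cyclobutenone 10 by 4π-electrocyclic cleavage of its C1–C4 bond to vinylketene 12, whose ketene C=C bond undergoes a [2+2] cycloaddition with the ynol ether, the ketene carbonyl carbon bonding to the alkyne CH and the former cyclobutenone C2 bonding to the C–OEt carbon, to give 4-vinylcyclobutenone 13. A second 4π opening gives dienylketene 14, and the benzene ring is closed by a thermal disrotatory 6π-electrocyclisation between the ketene carbon and the terminal methylene carbon, after which dienone 15 tautomerises to phenol 16. This is the Danheiser benzannulation of a cyclobutenone with an alkoxyalkyne, a known route to resorcinol monoethers. No stereocentre is formed in the product: the ring stereocentre of 13 is lost on ring opening and the racemic silyloxy carbinol is a spectator. The step needs only regioselectivity in the [2+2] event, and polarity secures it, since the unsubstituted carbon of ethoxyacetylene is its nucleophilic end and the ketene carbonyl carbon is the electrophilic one, so that OEt ends meta to OH, while the single substituent of 12 sits on the ketene β-carbon and lands meta to both oxygens. No reagent is present, so the TIPS ether and the chain should pass through untouched.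

Step 7
Reactants: 16 rac-3-ethoxy-5-{2-[(triisopropylsilyl)oxy]henicosyl}phenol
Product: 17 rac-{[1-(3,5-diethoxyphenyl)henicosan-2-yl]oxy}triisopropylsilane
Conditions: EtI (1.5 equiv), K2CO3 (2 equiv), DMF, 50 °C
Reagents that add atoms: iodoethane, CCI
Why: Williamson etherification of the phenoxide caps the free phenol, which would otherwise be attacked in the later alcohol oxidation, and makes both aryl oxygens the same ether for one final cleavage.

Step 8
Reactants: 17 rac-{[1-(3,5-diethoxyphenyl)henicosan-2-yl]oxy}triisopropylsilane
Product: 18 rac-1-(3,5-diethoxyphenyl)henicosan-2-ol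
Conditions: TBAF (2 equiv), THF, rt to 50 °C; then H2O
Reagents that add atoms: none
Why: Fluoride desilylation, driven by the Si–F bond, should free the secondary alcohol while the aryl ethyl ethers are inert.

Step 9
Reactants: 18 rac-1-(3,5-diethoxyphenyl)henicosan-2-ol
Product: 19 1-(3,5-diethoxyphenyl)henicosan-2-one
Conditions: Dess–Martin periodinane (1.3 equiv), CH2Cl2, rt
Reagents that add atoms: none
Why: Dess–Martin oxidation converts the secondary alcohol into the C2 ketone at room temperature, where the long-chain substrate stays dissolved, and with no free phenol present the electron-rich ring is not attacked.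

Step 10
Reactants: 19 1-(3,5-diethoxyphenyl)henicosan-2-one
Product: 20 1-(3,5-dihydroxyphenyl)henicosan-2-one
Conditions: BBr3 (4 equiv), CH2Cl2, −78 °C to rt; then H2O, 0 °C
Reagents that add atoms: none
Why: Boron tribromide cleavage of aryl alkyl ethers (O–B complexation, then bromide attack at the ethyl carbon) should free both phenols, the ketone being carried as its boron complex and released on hydrolysis.

**Compound list**

1 | 1-eicosanol | CCCCCCCCCCCCCCCCCCCCO | starting material
2 | icosanal | CCCCCCCCCCCCCCCCCCCC=O | intermediate
3 | propargyl bromide | C#CCBr | starting material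
4 | allenylzinc bromide (formed in situ) | C=C=C[Zn]Br | intermediate
5 | rac-tricos-1-yn-4-ol | C#CCC(O)CCCCCCCCCCCCCCCCCCC | intermediate
6 | rac-triisopropyl(tricos-1-yn-4-yloxy)silane | C#CCC(O[Si](C(C)C)(C(C)C)C(C)C)CCCCCCCCCCCCCCCCCCC | intermediate
7 | trichloroacetyl chloride | ClC(Cl)(Cl)C(Cl)=O | starting material
8 | dichloroketene (formed in situ) | ClC(Cl)=C=O | intermediate
9 | rac-4,4-dichloro-3-{2-[(triisopropylsilyl)oxy]henicosyl}cyclobut-2-en-1-one | O=C1C=C(CC(O[Si](C(C)C)(C(C)C)C(C)C)CCCCCCCCCCCCCCCCCCC)C1(Cl)Cl | intermediate
10 | rac-3-{2-[(triisopropylsilyl)oxy]henicosyl}cyclobut-2-en-1-one | O=C1C=C(CC(O[Si](C(C)C)(C(C)C)C(C)C)CCCCCCCCCCCCCCCCCCC)C1 | intermediate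
11 | ethoxyacetylene | CCOC#C | starting material
12 | vinylketene, 3-methylidene-5-[(triisopropylsilyl)oxy]tetracos-1-en-1-one (not isolated) | O=C=CC(=C)CC(O[Si](C(C)C)(C(C)C)C(C)C)CCCCCCCCCCCCCCCCCCC | intermediate
13 | 4-vinylcyclobutenone, 3-ethoxy-4-{4-[(triisopropylsilyl)oxy]tricos-1-en-2-yl}cyclobut-2-en-1-one, mixture of diastereomers (not isolated) | O=C1C=C(OCC)C1C(=C)CC(O[Si](C(C)C)(C(C)C)C(C)C)CCCCCCCCCCCCCCCCCCC | intermediate
14 | dienylketene, (3E)-3-ethoxy-5-methylidene-7-[(triisopropylsilyl)oxy]hexacosa-1,3-dien-1-one (not isolated) | O=C=C/C(OCC)=C\C(=C)CC(O[Si](C(C)C)(C(C)C)C(C)C)CCCCCCCCCCCCCCCCCCC | intermediate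
15 | cyclohexa-2,4-dienone, 3-ethoxy-5-{2-[(triisopropylsilyl)oxy]henicosyl}cyclohexa-2,4-dien-1-one (not isolated) | O=C1C=C(OCC)C=C(CC(O[Si](C(C)C)(C(C)C)C(C)C)CCCCCCCCCCCCCCCCCCC)C1 | intermediate
16 | rac-3-ethoxy-5-{2-[(triisopropylsilyl)oxy]henicosyl}phenol | CCOc1cc(O)cc(CC(O[Si](C(C)C)(C(C)C)C(C)C)CCCCCCCCCCCCCCCCCCC)c1 | intermediate
17 | rac-{[1-(3,5-diethoxyphenyl)henicosan-2-yl]oxy}triisopropylsilane | CCOc1cc(OCC)cc(CC(O[Si](C(C)C)(C(C)C)C(C)C)CCCCCCCCCCCCCCCCCCC)c1 | intermediate
18 | rac-1-(3,5-diethoxyphenyl)henicosan-2-ol | CCOc1cc(OCC)cc(CC(O)CCCCCCCCCCCCCCCCCCC)c1 | intermediate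
19 | 1-(3,5-diethoxyphenyl)henicosan-2-one | CCOc1cc(OCC)cc(CC(=O)CCCCCCCCCCCCCCCCCCC)c1 | intermediate
20 | 1-(3,5-dihydroxyphenyl)henicosan-2-one | CCCCCCCCCCCCCCCCCCCC(=O)Cc1cc(O)cc(O)c1 | target

**Step count**

Total steps: 10. Longest linear sequence: 10 steps (1-eicosanol to the target; the other starting materials are bought).

**Steps most likely to fail**

Step 6. The cyclobutenone opens only slowly at 80 °C, while ethoxyacetylene is lost by retro-ene fragmentation to ketene and ethylene. The phenol being formed can also intercept the vinylketene as an aryl ester, so conversion may stall. Fallback: the aromatic ring is bought instead of built. Setting out from icosanal 2, commercial 3,5-dimethoxybenzyl chloride is converted with magnesium in THF (0 °C, high dilution) into (3,5-dimethoxybenzyl)magnesium chloride F1. This is added to 2 at −78 °C and worked up with 1 M HCl to give 1-(3,5-dimethoxyphenyl)henicosan-2-ol F2. Dess–Martin oxidation gives 1-(3,5-dimethoxyphenyl)henicosan-2-one F3, and BBr3 in CH2Cl2 cleaves both methyl ethers, coming back to the route at target 20.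

Step 4. Dichloroketene may oligomerise, and zinc chloride may degrade the product faster than the ketene adds to a waxy, dilute alkyne; the silyl ether may be partly lost to the Lewis acid. Fallback: a chlorine-free keteniminium cycloaddition. Setting out from alkyne 6, N,N-dimethylacetamide is activated with Tf2O and 2,4,6-collidine in refluxing 1,2-dichloroethane to N,N-dimethylketeniminium triflate F4. This adds across the alkyne to give N,N-dimethyl-3-{2-[(triisopropylsilyl)oxy]henicosyl}cyclobut-2-en-1-iminium triflate F5. Hydrolysis with aqueous NaHCO3 comes back to the route at cyclobutenone 10, so that compound 9 and step 5 are bypassed.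

Step 10. The two ethyl ethers cleave slowly, and boron enolate formation at the doubly activated C1 methylene can compete, leading to self-condensation or alkylation of the freed resorcinol ring by the activated ketone. Fallback: the phenols are freed before the ketone exists and carried through the oxidation as silyl ethers. Setting out from alcohol 18, BBr3 in CH2Cl2 (−78 to 0 °C; the carbinol is held as its borate and returns on hydrolysis) gives 5-(2-hydroxyhenicosyl)benzene-1,3-diol F6. TBSCl (2.1 equiv) and imidazole in DMF at 0 °C silylate the two phenols in preference to the hindered secondary alcohol, giving 1-{3,5-bis[(tert-butyldimethylsilyl)oxy]phenyl}henicosan-2-ol F7. Dess–Martin oxidation gives 1-{3,5-bis[(tert-butyldimethylsilyl)oxy]phenyl}henicosan-2-one F8, and TBAF buffered with acetic acid in THF at 0 °C removes both aryl silyl ethers, coming back to the route at target 20.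

**Further compounds**

F1 | step 6 | (3,5-dimethoxybenzyl)magnesium chloride | COc1cc(C[Mg]Cl)cc(OC)c1
F2 | step 6 | rac-1-(3,5-dimethoxyphenyl)henicosan-2-ol | COc1cc(OC)cc(CC(O)CCCCCCCCCCCCCCCCCCC)c1
F3 | step 6 | 1-(3,5-dimethoxyphenyl)henicosan-2-one | COc1cc(OC)cc(CC(=O)CCCCCCCCCCCCCCCCCCC)c1
F4 | step 4 | N,N-dimethylketeniminium triflate | C=C=[N+](C)C.[O-]S(=O)(=O)C(F)(F)F
F5 | step 4 | rac-N,N-dimethyl-3-{2-[(triisopropylsilyl)oxy]henicosyl}cyclobut-2-en-1-iminium triflate | C[N+](C)=C1C=C(CC(O[Si](C(C)C)(C(C)C)C(C)C)CCCCCCCCCCCCCCCCCCC)C1.[O-]S(=O)(=O)C(F)(F)F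
F6 | step 10 | rac-5-(2-hydroxyhenicosyl)benzene-1,3-diol | Oc1cc(O)cc(CC(O)CCCCCCCCCCCCCCCCCCC)c1
F7 | step 10 | rac-1-{3,5-bis[(tert-butyldimethylsilyl)oxy]phenyl}henicosan-2-ol | CC(C)(C)[Si](C)(C)Oc1cc(O[Si](C)(C)C(C)(C)C)cc(CC(O)CCCCCCCCCCCCCCCCCCC)c1
F8 | step 10 | 1-{3,5-bis[(tert-butyldimethylsilyl)oxy]phenyl}henicosan-2-one | CC(C)(C)[Si](C)(C)Oc1cc(O[Si](C)(C)C(C)(C)C)cc(CC(=O)CCCCCCCCCCCCCCCCCCC)c1
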